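The tetralone ring (C1–C4, C4a, C8a) is made from the five-membered ring of an indanone. In that indanone C1 is already bonded to C8a, the arene carbon flanked by the C8 oxygen that Friedel–Crafts acylation cannot reach, and C4 already carries the naphthyl group as a set stereocentre. The key step inserts C2: a cyclopropanol fused across C1–C3 is oxidised by one electron at oxygen, the shared C1–C3 bond breaks with release of ring strain, and the five-membered ring becomes the six-membered aryl ketone in one operation, without touching C4. The precursor is a 1-hydroxy-benzobicyclo[3.1.0]hexene; its indanone parent comes from an enantioselective rhodium cascade on a propargylic alcohol.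

Key step: step 8

Remark: 1 and 4 are taken as purchasable; the sense of induction in step 5 is not asserted, and the ligand antipode that gives (S)-7 is fixed in a first small run. The target stereocentre C4 is (S).

Step 1
Reactants: 1 5-methoxynaphthalen-1-ol
Product: 2 4-bromo-5-methoxynaphthalen-1-ol
Conditions: NBS (1.0 equiv), MeCN, −20 → 0 °C
Reagents that add atoms: N-bromosuccinimide, O=C1CCC(=O)N1Br
Why: Electrophilic aromatic bromination should go para to the free OH, the strongest donor (C4, peri to OMe), by analogy with 1-naphthol and 1,5-dimethoxynaphthalene under NBS/MeCN, while low temperature and one equivalent hold back 2-bromo and dibromo products.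

Step 2
Reactants: 2 4-bromo-5-methoxynaphthalen-1-ol
Product: 3 1-(benzyloxy)-4-bromo-5-methoxynaphthalene
Conditions: BnBr, K2CO3, DMF, rt
Reagents that add atoms: benzyl bromide, BrCc1ccccc1
Why: Williamson etherification of the naphtholate masks the acidic OH for the organometallic steps with a group that leaves together with the other benzyl ethers at the end.

Step 3
Reactants: 4 2,3-bis(benzyloxy)benzaldehyde
Product: 5 rac-1-[2,3-bis(benzyloxy)phenyl]prop-2-yn-1-ol
Conditions: HC≡CMgBr, THF, 0 °C; aqueous work-up
Reagents that add atoms: ethynylmagnesium bromide, C#C[Mg]Br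
Why: Grignard 1,2-addition to the aldehyde; the carbinol may be racemic because this carbon becomes the ketone carbon in step 5.

Step 4
Reactants: 3 1-(benzyloxy)-4-bromo-5-methoxynaphthalene; 5 rac-1-[2,3-bis(benzyloxy)phenyl]prop-2-yn-1-ol
Product: 6 rac-1-[2,3-bis(benzyloxy)phenyl]-3-[4-(benzyloxy)-8-methoxynaphthalen-1-yl]prop-2-yn-1-ol
Conditions: Pd(PhCN)2Cl2 (3 mol %), [HP(t-Bu)3]BF4 (6 mol %), CuI (2 mol %), i-Pr2NH, dioxane, rt
Reagents that add atoms: none
Why: Sonogashira coupling with the Pd/P(t-Bu)3 system should couple the electron-rich, peri-hindered aryl bromide at room temperature, which avoids base-induced isomerisation of the propargylic alcohol to the enone.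

Step 5
Reactants: 6 rac-1-[2,3-bis(benzyloxy)phenyl]-3-[4-(benzyloxy)-8-methoxynaphthalen-1-yl]prop-2-yn-1-ol
Product: 7 (3S)-6,7-bis(benzyloxy)-3-[4-(benzyloxy)-8-methoxynaphthalen-1-yl]-2,3-dihydro-1H-inden-1-one
Conditions: [Rh(OH)(cod)]2 (2.5 mol %), DTBM-SEGPHOS (6 mol %, enantiomer as required for (S)-7), dioxane, 60 °C
Reagents that add atoms: none
Why: Rhodium-catalysed asymmetric isomerisation of an α-arylpropargyl alcohol to a 3-substituted indanone: β-hydride elimination from the rhodium alkoxide gives the metal-bound ynone and Rh–H, hydrorhodation and a 1,4-rhodium shift move the metal to the only free ortho position (the other carries OBn), and the aryl–rhodium adds to the β-naphthyl enone inside the chiral bisphosphine pocket, which should set C3 as (S) from either enantiomer of 6.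

Step 6
Reactants: 7 (3S)-6,7-bis(benzyloxy)-3-[4-(benzyloxy)-8-methoxynaphthalen-1-yl]-2,3-dihydro-1H-inden-1-one
Product: 9 {[(1S)-4,5-bis(benzyloxy)-1-[4-(benzyloxy)-8-methoxynaphthalen-1-yl]-1H-inden-3-yl]oxy}trimethylsilane, via lithium enolate 8 (not isolated)
Conditions: LiHMDS, THF, −78 °C; then TMSCl, −78 → 0 °C; pentane, filtration
Reagents that add atoms: chlorotrimethylsilane, C[Si](C)(C)Cl
Why: Kinetic deprotonation at the only α-CH2 and O-silylation give the silyl enol ether, and cold, non-aqueous handling without trialkylamine should prevent 1,3-prototropy at the acidic C1–H of the 1-arylindene, so the stereocentre is kept.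

Step 7
Reactants: 9 {[(1S)-4,5-bis(benzyloxy)-1-[4-(benzyloxy)-8-methoxynaphthalen-1-yl]-1H-inden-3-yl]oxy}trimethylsilane
Product: 11 (1aS,6S,6aR)-2,3-bis(benzyloxy)-6-[4-(benzyloxy)-8-methoxynaphthalen-1-yl]-6,6a-dihydrocyclopropa[a]inden-1a(1H)-ol (OH on the ring-fusion carbon next to the arene, cyclopropane CH2 anti to the naphthyl group), via silyl ether 10 (not isolated)
Conditions: Et2Zn, CH2I2, CH2Cl2, 0 °C → rt; then MeOH, K2CO3 (cat.), 0 °C → rt
Reagents that add atoms: diiodomethane, ICI
Why: Simmons–Smith cyclopropanation (Furukawa variant) of the electron-rich enol ether double bond from the face anti to the naphthyl group should set 1aS and 6aR (both centres vanish in step 8, so this selectivity is not critical), and methanolysis of the Si–O bond frees the cyclopropanol.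

Step 8
Reactants: 11 (1aS,6S,6aR)-2,3-bis(benzyloxy)-6-[4-(benzyloxy)-8-methoxynaphthalen-1-yl]-6,6a-dihydrocyclopropa[a]inden-1a(1H)-ol
Product: 12 (4S)-7,8-bis(benzyloxy)-4-[4-(benzyloxy)-8-methoxynaphthalen-1-yl]-3,4-dihydronaphthalen-1(2H)-one
Conditions: Mn(pic)3 (2.4 equiv), Bu3SnH (4 equiv, 0.4 M), DMF, 0 °C
Reagents that add atoms: none
Why: Ligand exchange gives the Mn(III) cyclopropanolate, and inner-sphere one-electron oxidation opens the ring-fusion bond C1a–C6a (future C1–C3) to the aryl ketone and the secondary C3 radical of the enlarged ring, which takes a hydrogen atom from Bu3SnH. The closest known reaction type is the oxidative radical ring enlargement of bicyclo[n.1.0]alkan-1-ols and their silyl ethers with Mn(III) picolinate or Fe(III) salts, here with stannane termination. No ring is closed by a new bond: the six-membered ring arises when the zero-atom bridge of the benzobicyclo[3.1.0]hexene is cut, so the five-membered ring takes in the cyclopropane CH2 as C2 (5→6 expansion driven by about 27 kcal/mol of cyclopropane strain). No stereocentre is formed; C4 is not a radical site and should keep its (S) configuration, while the two cyclopropane stereocentres disappear. The step needs internal rather than external C–C scission, which the more stable secondary radical and the conjugated aryl ketone from the internal cut should secure (ionic opening would give the 2-methylindanone instead). It also needs hydrogen transfer to outrun a 1,2-naphthyl shift from C4 to C3 and oxidation to the enone, which would aromatise to the naphthol; excess stannane at high concentration and the weak oxidant are chosen for this.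

Step 9
Reactants: 12 (4S)-7,8-bis(benzyloxy)-4-[4-(benzyloxy)-8-methoxynaphthalen-1-yl]-3,4-dihydronaphthalen-1(2H)-one
Product: 13 (4S)-7,8-dihydroxy-4-(4-hydroxy-8-methoxynaphthalen-1-yl)-3,4-dihydronaphthalen-1(2H)-one
Conditions: H2 (1 atm), 10 % Pd/C, EtOAc–MeOH, rt
Reagents that add atoms: none
Why: Hydrogenolysis should cleave the three aryl benzyl ethers while the aryl methyl ether, the C4–H stereocentre and, at 1 atm with the reaction stopped after three equivalents of H2, the aryl ketone stay untouched.

Compound list
1 | 5-methoxynaphthalen-1-ol | COc1cccc2c(O)cccc12 | starting material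
2 | 4-bromo-5-methoxynaphthalen-1-ol | COc1cccc2c(O)ccc(Br)c12 | intermediate
3 | 1-(benzyloxy)-4-bromo-5-methoxynaphthalene | COc1cccc2c(OCc3ccccc3)ccc(Br)c12 | intermediate
4 | 2,3-bis(benzyloxy)benzaldehyde | O=Cc1cccc(OCc2ccccc2)c1OCc1ccccc1 | starting material
5 | rac-1-[2,3-bis(benzyloxy)phenyl]prop-2-yn-1-ol | C#CC(O)c1cccc(OCc2ccccc2)c1OCc1ccccc1 | intermediate
6 | rac-1-[2,3-bis(benzyloxy)phenyl]-3-[4-(benzyloxy)-8-methoxynaphthalen-1-yl]prop-2-yn-1-ol | COc1cccc2c(OCc3ccccc3)ccc(C#CC(O)c3cccc(OCc4ccccc4)c3OCc3ccccc3)c12 | intermediate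
7 | (3S)-6,7-bis(benzyloxy)-3-[4-(benzyloxy)-8-methoxynaphthalen-1-yl]-2,3-dihydro-1H-inden-1-one | COc1cccc2c(OCc3ccccc3)ccc([C@@H]3CC(=O)c4c3ccc(OCc3ccccc3)c4OCc3ccccc3)c12 | intermediate
8 | lithium (1S)-4,5-bis(benzyloxy)-1-[4-(benzyloxy)-8-methoxynaphthalen-1-yl]-1H-inden-3-olate (lithium enolate of 7, formed in the flask) | COc1cccc2c(OCc3ccccc3)ccc([C@@H]3C=C(O[Li])c4c3ccc(OCc3ccccc3)c4OCc3ccccc3)c12 | intermediate
9 | {[(1S)-4,5-bis(benzyloxy)-1-[4-(benzyloxy)-8-methoxynaphthalen-1-yl]-1H-inden-3-yl]oxy}trimethylsilane | COc1cccc2c(OCc3ccccc3)ccc([C@@H]3C=C(O[Si](C)(C)C)c4c3ccc(OCc3ccccc3)c4OCc3ccccc3)c12 | intermediate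
10 | {[(1aS,6S,6aR)-2,3-bis(benzyloxy)-6-[4-(benzyloxy)-8-methoxynaphthalen-1-yl]-6,6a-dihydrocyclopropa[a]inden-1a(1H)-yl]oxy}trimethylsilane (trimethylsilyl ether of 11, formed in the flask) | C[Si](C)(C)O[C@@]12C[C@@H]1[C@@H](c1ccc(OCc3ccccc3)c3cccc(OC)c13)c1ccc(OCc3ccccc3)c(OCc3ccccc3)c12 | intermediate
11 | (1aS,6S,6aR)-2,3-bis(benzyloxy)-6-[4-(benzyloxy)-8-methoxynaphthalen-1-yl]-6,6a-dihydrocyclopropa[a]inden-1a(1H)-ol | O[C@@]12C[C@@H]1[C@@H](c1ccc(OCc3ccccc3)c3cccc(OC)c13)c1ccc(OCc3ccccc3)c(OCc3ccccc3)c12 | intermediate
12 | (4S)-7,8-bis(benzyloxy)-4-[4-(benzyloxy)-8-methoxynaphthalen-1-yl]-3,4-dihydronaphthalen-1(2H)-one | COc1cccc2c(OCc3ccccc3)ccc([C@@H]3CCC(=O)c4c3ccc(OCc3ccccc3)c4OCc3ccccc3)c12 | intermediate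
13 | (4S)-7,8-dihydroxy-4-(4-hydroxy-8-methoxynaphthalen-1-yl)-3,4-dihydronaphthalen-1(2H)-one | COc1cccc2c(O)ccc([C@@H]3CCC(=O)c4c3ccc(O)c4O)c12 | target

Total step count: 9. Longest linear sequence: 8 steps (1 → 2 → 3 → 6 → 7 → 9 → 11 → 12 → 13; steps 1, 2, 4, 5, 6, 7, 8, 9).

Steps most likely to fail

Step 5. The cascade may stall after hydrorhodation, so that only the open-chain enone forms, or the aryl–rhodium may add to the hindered β-naphthyl enone with poor facial selectivity. The fallback sets out from 6 and comes back at 7. Compound 6 would be isomerised by the same cascade with an achiral catalyst ([Rh(OH)(cod)]2, rac-BINAP, dioxane, 60 °C) to the racemic indanone F1. IBX dehydrogenation (DMSO, 65 °C) would then give 6,7-bis(benzyloxy)-3-[4-(benzyloxy)-8-methoxynaphthalen-1-yl]-1H-inden-1-one F2. Copper hydride-catalysed asymmetric conjugate reduction (Cu(OAc)2·H2O, DTBM-SEGPHOS antipode chosen as in the remark, PMHS, t-BuOH, toluene, 0 °C) should deliver hydride to one face of the β,β-diaryl enone and return 7.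

Step 8. The ring-enlarged C3 radical may live long enough for the naphthyl group to migrate from C4 to C3, or for oxidation and elimination toward the naphthol. The fallback sets out from 11 and comes back at 12. Compound 11 would be opened with FeCl3 (2.2 equiv) in DMF at 0 °C, where chlorine-atom transfer from iron(III) should capture the radical at once and give (4S)-7,8-bis(benzyloxy)-4-[4-(benzyloxy)-8-methoxynaphthalen-1-yl]-3-chloro-3,4-dihydronaphthalen-1(2H)-one F3 as a mixture of C3 epimers. The C–Cl bond would then be reduced in a separate radical step with Bu3SnH, catalytic PhSeSePh (benzeneselenol as a fast hydrogen donor) and Et3B/air in toluene at 0 °C → rt, to give 12.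

Step 6. The 1-arylindene silyl enol ether may lose its C1 configuration through base-mediated prototropic shift, or hydrolyse before cyclopropanation. The fallback sets out from 7 and comes back at 11. The lithium enolate 8 (LiHMDS, THF, −78 °C) would not be silylated but cyclopropanated in the same flask with the samarium carbenoid from CH2I2 and SmI2 (−78 → 0 °C). Aqueous work-up should give cyclopropanol 11 directly and bypass 9 and 10; this fallback makes no new compound (F0).

Further compounds
F1 | step 5 | rac-6,7-bis(benzyloxy)-3-[4-(benzyloxy)-8-methoxynaphthalen-1-yl]-2,3-dihydro-1H-inden-1-one | COc1cccc2c(OCc3ccccc3)ccc(C3CC(=O)c4c3ccc(OCc3ccccc3)c4OCc3ccccc3)c12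
F2 | step 5 | 6,7-bis(benzyloxy)-3-[4-(benzyloxy)-8-methoxynaphthalen-1-yl]-1H-inden-1-one | COc1cccc2c(OCc3ccccc3)ccc(C3=CC(=O)c4c3ccc(OCc3ccccc3)c4OCc3ccccc3)c12
F3 | step 8 | (4S)-7,8-bis(benzyloxy)-4-[4-(benzyloxy)-8-methoxynaphthalen-1-yl]-3-chloro-3,4-dihydronaphthalen-1(2H)-one (C3 epimers) | COc1cccc2c(OCc3ccccc3)ccc([C@@H]3C(Cl)CC(=O)c4c3ccc(OCc3ccccc3)c4OCc3ccccc3)c12
F0 | step 6 | none | none
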